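**Plan**

- Retrosynthesis: the five phenols are masked as benzyl ethers. The first cut is the C2–C1' bond between the dihydropyranone ring of the flavanone half and its 2-aryl ring, giving 5,7-bis(benzyloxy)chromone and an arylboronic acid that already carries the whole flavone.
- Enabling feature: C2 of the flavanone is the β-carbon of the O1–C2–C3–C4=O unit, so at the chromone oxidation level it is an unsubstituted enone terminus. C2 of the flavone ring is blocked by its 4-methoxyphenyl group, and C1' has two ortho hydrogens and a para oxygen.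
- Second cut: the biaryl bond flavone C8–aryl C3' (Suzuki–Miyaura, with chlorine as a latent boron). Third cut: the flavone pyranone ring (O1–C2, via a 2'-hydroxychalcone).
- Forward: one dibenzylated phloroacetophenone feeds both halves. The chromone ring is closed from an enaminone; the flavone ring by oxidative chalcone cyclisation after ortho-iodination; then biaryl coupling, borylation, union and global hydrogenolysis.
- Stereochemistry: the single stereocentre C2 (S) is created in the union itself by ligand-controlled, enantioface-selective aryl–palladium insertion. Only neutral conditions follow, so the ring is not opened again.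

Key step: step 8

Remark 1: the C8–C3' biaryl axis (three ortho oxygens, one ortho hydrogen) is taken as configurationally labile at room temperature, in line with the target being drawn without an axial descriptor; no step controls it.

Remark 2: the sense of induction is taken from the known behaviour of the palladium/pyridine-oxazoline system with chromone and simple arylboronic acids, where the (S)-ligand gives (R)-2-arylchroman-4-ones; the (R)-ligand is therefore specified for the 2S product.

**Route**

Step 1
Reactants: 1 2',4',6'-trihydroxyacetophenone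
Product: 2 1-[2,4-bis(benzyloxy)-6-hydroxyphenyl]ethan-1-one
Conditions: BnBr (2.1 equiv), K2CO3, DMF, 0 °C to rt
Reagents that add atoms: benzyl bromide, BrCc1ccccc1
Why: Williamson ether synthesis; the para hydroxyl and one ortho hydroxyl should be alkylated, while the remaining ortho hydroxyl is held in a hydrogen bond to the ketone and resists carbonate-mediated benzylation.

Step 2
Reactants: 2 1-[2,4-bis(benzyloxy)-6-hydroxyphenyl]ethan-1-one
Product: 4 5,7-bis(benzyloxy)-4H-chromen-4-one, via enaminone 3 (not isolated)
Conditions: Me2NCH(OMe)2, toluene, 100 °C; then conc. HCl, CH2Cl2, 40 °C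
Reagents that add atoms: N,N-dimethylformamide dimethyl acetal, COC(OC)N(C)C
Why: Enaminone route to chromones; condensation of the methyl ketone with the formamide acetal should give the enaminone, and acid then drives 6-endo addition of the phenol to the β-carbon with loss of dimethylamine.

Step 3
Reactants: 2 1-[2,4-bis(benzyloxy)-6-hydroxyphenyl]ethan-1-one
Product: 5 1-[4,6-bis(benzyloxy)-2-hydroxy-3-iodophenyl]ethan-1-one
Conditions: I2 (0.4 equiv), HIO3 (0.2 equiv), EtOH/H2O, 40 °C
Reagents that add atoms: iodine, II; iodic acid, OI(=O)=O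
Why: Electrophilic aromatic iodination; attack should occur at C3, ortho to the free phenol and para to a benzyloxy group, rather than at the more crowded C5 between two benzyloxy groups, as is known for the corresponding dimethyl ether.

Step 4
Reactants: 5 1-[4,6-bis(benzyloxy)-2-hydroxy-3-iodophenyl]ethan-1-one; 6 4-methoxybenzaldehyde
Product: 7 (E)-1-[4,6-bis(benzyloxy)-2-hydroxy-3-iodophenyl]-3-(4-methoxyphenyl)prop-2-en-1-one
Conditions: KOH (aq.), EtOH/THF, rt
Reagents that add atoms: none
Why: Claisen–Schmidt condensation of a methyl ketone with a non-enolisable aldehyde; dehydration of the aldol should give the thermodynamically favoured E-enone.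

Step 5
Reactants: 7 (E)-1-[4,6-bis(benzyloxy)-2-hydroxy-3-iodophenyl]-3-(4-methoxyphenyl)prop-2-en-1-one
Product: 9 5,7-bis(benzyloxy)-8-iodo-2-(4-methoxyphenyl)-4H-chromen-4-one, via racemic iodoflavanone 8 (not isolated)
Conditions: I2 (10 mol%), DMSO, 120 °C
Reagents that add atoms: none
Why: Iodine-catalysed oxidative cyclisation of a 2'-hydroxychalcone (6-endo oxa-Michael closure to the flavanone, then iodine-mediated dehydrogenation with DMSO as terminal oxidant); only the single free phenol can close, which fixes the iodine at C8, and the catalytic iodine loading should keep nuclear iodine exchange low.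

Step 6
Reactants: 9 5,7-bis(benzyloxy)-8-iodo-2-(4-methoxyphenyl)-4H-chromen-4-one; 10 [2-(benzyloxy)-5-chlorophenyl]boronic acid
Product: 11 5,7-bis(benzyloxy)-8-[2-(benzyloxy)-5-chlorophenyl]-2-(4-methoxyphenyl)-4H-chromen-4-one
Conditions: Pd(PPh3)4 (5 mol%), K2CO3 (2 M aq.), DME, 85 °C
Reagents that add atoms: none
Why: Suzuki–Miyaura coupling; oxidative addition into the C–I bond is far faster than into the electron-rich C–Cl bond with this triphenylphosphine catalyst, so the chlorine should survive as the handle for the next step.

Step 7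
Reactants: 11 5,7-bis(benzyloxy)-8-[2-(benzyloxy)-5-chlorophenyl]-2-(4-methoxyphenyl)-4H-chromen-4-one
Product: 12 {4-(benzyloxy)-3-[5,7-bis(benzyloxy)-2-(4-methoxyphenyl)-4-oxo-4H-chromen-8-yl]phenyl}boronic acid
Conditions: B2(OH)4, (XPhos)Pd(2'-aminobiphenyl-2-yl)Cl (second-generation XPhos palladacycle, 2 mol%), XPhos, KOAc, EtOH/THF, 80 °C
Reagents that add atoms: tetrahydroxydiboron, OB(O)B(O)O
Why: Palladium-catalysed Miyaura-type borylation of an aryl chloride with tetrahydroxydiboron, which should give the free boronic acid directly; the bulky dialkylbiarylphosphine activates the electron-rich C–Cl bond, and acetate is too weak a base to touch the benzyl ethers or the flavone.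

Step 8
Reactants: 12 {4-(benzyloxy)-3-[5,7-bis(benzyloxy)-2-(4-methoxyphenyl)-4-oxo-4H-chromen-8-yl]phenyl}boronic acid; 4 5,7-bis(benzyloxy)-4H-chromen-4-one
Product: 13 5,7-bis(benzyloxy)-8-{2-(benzyloxy)-5-[(2S)-5,7-bis(benzyloxy)-4-oxochroman-2-yl]phenyl}-2-(4-methoxyphenyl)-4H-chromen-4-one
Conditions: Pd(OCOCF3)2 (10 mol%), (R)-4-tert-butyl-2-(pyridin-2-yl)-4,5-dihydrooxazole (12 mol%), NH4PF6 (30 mol%), H2O (5 equiv), ClCH2CH2Cl, 60 °C; 4 in 1.5-fold excess
Reagents that add atoms: none
Why: A cationic divalent palladium complex of the pyridine-oxazoline ligand transmetalates with boronic acid 12, the aryl–palladium species inserts syn across the C2=C3 bond of chromone 4 with the aryl group going to C2 (the β-carbon of the O1–C2=C3–C4=O vinylogous ester), and the resulting palladium enolate is protonated by water, which releases 13 and returns divalent palladium without any redox change. The closest known reaction type is the palladium/pyridine-oxazoline-catalysed enantioselective conjugate addition of arylboronic acids to chromones, which gives 2-arylchroman-4-ones directly. No ring is closed in this step: the dihydropyranone ring of the flavanone is the pre-formed pyranone ring of 4, saturated by the addition. The new stereocentre C2 is set in the insertion under control of the tert-butyl group of the (R)-ligand, which leaves only one enantioface of the bound chromone open to the migrating aryl group and should give the 2S configuration. The step needs site selectivity between two chromone-type acceptors, and substitution secures it: C2 of 4 carries only hydrogen, whereas C2 of the flavone unit inside 12 carries the 4-methoxyphenyl ring and would have to become a quaternary centre. The non-basic medium should keep the product from opening by retro-oxa-Michael reaction, so the configuration should hold, and the boron-bearing carbon of 12 has two ortho hydrogens, so transmetalation is not hindered.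

Step 9
Reactants: 13 5,7-bis(benzyloxy)-8-{2-(benzyloxy)-5-[(2S)-5,7-bis(benzyloxy)-4-oxochroman-2-yl]phenyl}-2-(4-methoxyphenyl)-4H-chromen-4-one
Product: 14 2,3-dihydropodocarpusflavone A, 8-{5-[(2S)-5,7-dihydroxy-4-oxochroman-2-yl]-2-hydroxyphenyl}-5,7-dihydroxy-2-(4-methoxyphenyl)-4H-chromen-4-one
Conditions: H2 (1 atm), 10% Pd/C, EtOAc/THF, rt
Reagents that add atoms: none
Why: Catalytic hydrogenolysis of the five benzyl ethers; the medium is neutral, so C2 cannot epimerise by ring opening, and the aryl methyl ether, the flavone enone and the aryl ketone should not be reduced at ambient pressure and temperature if the reaction is stopped at full debenzylation.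

**Compound list**

1 | 2',4',6'-trihydroxyacetophenone | CC(=O)c1c(O)cc(O)cc1O | starting material
2 | 1-[2,4-bis(benzyloxy)-6-hydroxyphenyl]ethan-1-one | CC(=O)c1c(O)cc(OCc2ccccc2)cc1OCc1ccccc1 | intermediate
3 | (E)-1-[2,4-bis(benzyloxy)-6-hydroxyphenyl]-3-(dimethylamino)prop-2-en-1-one | CN(C)/C=C/C(=O)c1c(O)cc(OCc2ccccc2)cc1OCc1ccccc1 | intermediate
4 | 5,7-bis(benzyloxy)-4H-chromen-4-one | O=c1ccoc2cc(OCc3ccccc3)cc(OCc3ccccc3)c12 | intermediate
5 | 1-[4,6-bis(benzyloxy)-2-hydroxy-3-iodophenyl]ethan-1-one | CC(=O)c1c(O)c(I)c(OCc2ccccc2)cc1OCc1ccccc1 | intermediate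
6 | 4-methoxybenzaldehyde | COc1ccc(C=O)cc1 | starting material
7 | (E)-1-[4,6-bis(benzyloxy)-2-hydroxy-3-iodophenyl]-3-(4-methoxyphenyl)prop-2-en-1-one | COc1ccc(/C=C/C(=O)c2c(O)c(I)c(OCc3ccccc3)cc2OCc2ccccc2)cc1 | intermediate
8 | racemic 5,7-bis(benzyloxy)-8-iodo-2-(4-methoxyphenyl)chroman-4-one | COc1ccc(C2CC(=O)c3c(OCc4ccccc4)cc(OCc4ccccc4)c(I)c3O2)cc1 | intermediate
9 | 5,7-bis(benzyloxy)-8-iodo-2-(4-methoxyphenyl)-4H-chromen-4-one | COc1ccc(-c2cc(=O)c3c(OCc4ccccc4)cc(OCc4ccccc4)c(I)c3o2)cc1 | intermediate
10 | [2-(benzyloxy)-5-chlorophenyl]boronic acid | OB(O)c1cc(Cl)ccc1OCc1ccccc1 | starting material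
11 | 5,7-bis(benzyloxy)-8-[2-(benzyloxy)-5-chlorophenyl]-2-(4-methoxyphenyl)-4H-chromen-4-one | COc1ccc(-c2cc(=O)c3c(OCc4ccccc4)cc(OCc4ccccc4)c(-c4cc(Cl)ccc4OCc4ccccc4)c3o2)cc1 | intermediate
12 | {4-(benzyloxy)-3-[5,7-bis(benzyloxy)-2-(4-methoxyphenyl)-4-oxo-4H-chromen-8-yl]phenyl}boronic acid | COc1ccc(-c2cc(=O)c3c(OCc4ccccc4)cc(OCc4ccccc4)c(-c4cc(B(O)O)ccc4OCc4ccccc4)c3o2)cc1 | intermediate
13 | 5,7-bis(benzyloxy)-8-{2-(benzyloxy)-5-[(2S)-5,7-bis(benzyloxy)-4-oxochroman-2-yl]phenyl}-2-(4-methoxyphenyl)-4H-chromen-4-one | COc1ccc(-c2cc(=O)c3c(OCc4ccccc4)cc(OCc4ccccc4)c(-c4cc([C@@H]5CC(=O)c6c(OCc7ccccc7)cc(OCc7ccccc7)cc6O5)ccc4OCc4ccccc4)c3o2)cc1 | intermediate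
14 | 2,3-dihydropodocarpusflavone A | COc1ccc(-c2cc(=O)c3c(O)cc(O)c(-c4cc([C@@H]5CC(=O)c6c(O)cc(O)cc6O5)ccc4O)c3o2)cc1 | target

**Step count**

Total steps: 9. Longest linear sequence: 8 steps (steps 1, 3, 4, 5, 6, 7, 8 and 9, from compound 1).

**Steps most likely to fail**

Step 8. What may go wrong: slow transmetalation or insertion with the large, polyoxygenated boronic acid, so that protodeboronation overtakes the addition, or an eroded enantiofacial preference. The fallback moves the union of the two large halves to the biaryl bond and sets out from chromone 4 and iodoflavone 9. Purchased [4-(benzyloxy)-3-chlorophenyl]boronic acid F1 would be added to 4 under the same Pd(OCOCF3)2/(R)-pyridine-oxazoline conditions, the small-partner regime of this reaction, to give (S)-5,7-bis(benzyloxy)-2-[4-(benzyloxy)-3-chlorophenyl]chroman-4-one F2. Miyaura borylation (B2pin2, Pd2(dba)3, XPhos, KOAc, dioxane, 100 °C) should convert it into (S)-5,7-bis(benzyloxy)-2-[4-(benzyloxy)-3-(4,4,5,5-tetramethyl-1,3,2-dioxaborolan-2-yl)phenyl]chroman-4-one F3. Suzuki–Miyaura coupling of this boronate with 9 (Pd(PPh3)4, CsF, DME, 80 °C, fluoride in place of carbonate to avoid retro-oxa-Michael opening) comes back to the route at 13.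

Step 9. What may go wrong: over-reduction during the long exposure that five benzyl ethers need, by hydrogenolytic opening of the benzylic C2–O bond of the flavanone ring or by saturation of the flavone C2=C3 bond. The fallback sets out from 13 and replaces hydrogenolysis by a non-reductive Lewis-acid debenzylation with BCl3 and pentamethylbenzene as benzyl cation scavenger (CH2Cl2, −78 °C). At this temperature the 4-methoxyphenyl methyl ether should be spared. It comes back at 14 and forms no new compound (F0).

Step 7. What may go wrong: protodechlorination or stalled conversion of the poorly ethanol-soluble substrate, and loss of the free boronic acid on isolation. The fallback sets out from 11 and goes through an isolable ester. Miyaura borylation with B2pin2 (Pd2(dba)3, XPhos, KOAc, dioxane, 100 °C) should give 5,7-bis(benzyloxy)-8-[2-(benzyloxy)-5-(4,4,5,5-tetramethyl-1,3,2-dioxaborolan-2-yl)phenyl]-2-(4-methoxyphenyl)-4H-chromen-4-one F4, which can be chromatographed. Oxidative cleavage of the pinacol ester (NaIO4, NH4OAc, acetone/H2O, rt) then comes back to the route at 12.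

**Further compounds**

F1 | step 8 | [4-(benzyloxy)-3-chlorophenyl]boronic acid (purchased) | OB(O)c1ccc(OCc2ccccc2)c(Cl)c1
F2 | step 8 | (S)-5,7-bis(benzyloxy)-2-[4-(benzyloxy)-3-chlorophenyl]chroman-4-one | Clc1cc([C@@H]2CC(=O)c3c(OCc4ccccc4)cc(OCc4ccccc4)cc3O2)ccc1OCc1ccccc1
F3 | step 8 | (S)-5,7-bis(benzyloxy)-2-[4-(benzyloxy)-3-(4,4,5,5-tetramethyl-1,3,2-dioxaborolan-2-yl)phenyl]chroman-4-one | CC1(C)OB(c2cc([C@@H]3CC(=O)c4c(OCc5ccccc5)cc(OCc5ccccc5)cc4O3)ccc2OCc2ccccc2)OC1(C)C
F0 | step 9 | none | none
F4 | step 7 | 5,7-bis(benzyloxy)-8-[2-(benzyloxy)-5-(4,4,5,5-tetramethyl-1,3,2-dioxaborolan-2-yl)phenyl]-2-(4-methoxyphenyl)-4H-chromen-4-one | COc1ccc(-c2cc(=O)c3c(OCc4ccccc4)cc(OCc4ccccc4)c(-c4cc(B5OC(C)(C)C(C)(C)O5)ccc4OCc4ccccc4)c3o2)cc1
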